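**Retrosynthetic overview**
- Last C–C bond: C11–C12 at the quaternary carbon. A tertiary C11 radical, made from a cesium oxalate under visible light, adds to (3E,7E)-4,8,12-trimethyltrideca-1,3,7,11-tetraene; desilylation then gives iridal.
- The Z-enal comes from the isopropenyl group (singlet-oxygen ene reaction, dehydration, base isomerisation). The C11 oxalate comes from the ketone by MeLi addition and acylation.
- The C6 side chain is set by enolate alkylation trans to the isopropenyl group. The C10 carbinol comes from the nucleophilic epoxide of (S)-carvone, opened by hydride.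
- The only ring is the cyclohexane ring of (S)-carvone; it is bought and no ring is formed. The tetraene comes from (2E,6E)-farnesol in two steps.

Ring locants in the Why lines are those of iridal: C6 (CH with the hydroxypropyl chain), C7 (alkylidene carbon), C8, C9, C10 (carbinol), C11 (quaternary carbon).
Assumption: (S)-(+)-carvone, tert-butyl(3-iodopropoxy)dimethylsilane and (2E,6E)-farnesol are bought.

**Route**

Step 1
Reactants: 1 (S)-(+)-carvone
Product: 2 (1S,4S,6S)-1-methyl-4-(prop-1-en-2-yl)-7-oxabicyclo[4.1.0]heptan-2-one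
Conditions: 30% H2O2, NaOH (0.3 equiv), MeOH, 0 °C
Reagents that add atoms: hydrogen peroxide, OO
Why: Weitz–Scheffer nucleophilic epoxidation; hydroperoxide adds axially to the enone β-carbon anti to the isopropenyl group, so the epoxide oxygen (the future C10–O) is trans to it.

Step 2
Reactants: 2 (1S,4S,6S)-1-methyl-4-(prop-1-en-2-yl)-7-oxabicyclo[4.1.0]heptan-2-one
Product: 3 (1S,2R,4S)-1-methyl-4-(prop-1-en-2-yl)cyclohexane-1,2-diol
Conditions: LiAlH4, THF, 0 to 40 °C; H2O, aq NaOH work-up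
Reagents that add atoms: none
Why: Hydride reduction of the ketone followed by SN2 epoxide opening at the less substituted carbon (C9) keeps the tertiary C10–O bond with retention; the new secondary carbinol (major epimer shown) is erased in Step 3.

Step 3
Reactants: 3 (1S,2R,4S)-1-methyl-4-(prop-1-en-2-yl)cyclohexane-1,2-diol
Product: 4 (2S,5S)-2-hydroxy-2-methyl-5-(prop-1-en-2-yl)cyclohexan-1-one
Conditions: Dess–Martin periodinane, CH2Cl2, 0 °C to rt
Reagents that add atoms: none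
Why: Dess–Martin oxidation touches only the secondary alcohol and gives the α-hydroxy ketone without changing C10 or C7.

Step 4
Reactants: 4 (2S,5S)-2-hydroxy-2-methyl-5-(prop-1-en-2-yl)cyclohexan-1-one; 5 tert-butyl(3-iodopropoxy)dimethylsilane
Product: 8 (2S,5S,6R)-6-[3-[(tert-butyldimethylsilyl)oxy]propyl]-2-methyl-5-(prop-1-en-2-yl)-2-[(triethylsilyl)oxy]cyclohexan-1-one, via dilithium enolate alkoxide 6 (not isolated), via lithium alkoxide 7 (not isolated)
Conditions: LiN(iPr)2 (2.2 equiv), THF, −78 to −20 °C; 5 (1.3 equiv), DMPU, −40 to 0 °C; Et3SiCl (1.5 equiv), 0 °C to rt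
Reagents that add atoms: chlorotriethylsilane, CC[Si](Cl)(CC)CC
Why: Dianion alkylation; the ketone can enolise only toward C6, and the enolate is alkylated anti to the adjacent isopropenyl group (trans, also the thermodynamic arrangement), which sets C6; the tertiary alkoxide is then silylated in the same flask.

Step 5
Reactants: 8 (2S,5S,6R)-6-[3-[(tert-butyldimethylsilyl)oxy]propyl]-2-methyl-5-(prop-1-en-2-yl)-2-[(triethylsilyl)oxy]cyclohexan-1-one
Product: 10 methyl (1R,2S,5S,6R)-6-[3-[(tert-butyldimethylsilyl)oxy]propyl]-1,2-dimethyl-5-(prop-1-en-2-yl)-2-[(triethylsilyl)oxy]cyclohexyl oxalate, via lithium tertiary alkoxide 9 (not isolated)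
Conditions: MeLi, THF, −78 °C; then ClC(O)CO2Me, −78 to 0 °C
Reagents that add atoms: methyllithium, [Li]C; methyl chlorooxoacetate, COC(=O)C(Cl)=O
Why: 1,2-Addition of MeLi to the hindered ketone and O-acylation of the alkoxide at −78 °C (before any silyl migration) give the tert-alkyl methyl oxalate; the C11 configuration (major epimer shown) does not matter because C11 becomes a planar radical in Step 10.

Step 6
Reactants: 10 methyl (1R,2S,5S,6R)-6-[3-[(tert-butyldimethylsilyl)oxy]propyl]-1,2-dimethyl-5-(prop-1-en-2-yl)-2-[(triethylsilyl)oxy]cyclohexyl oxalate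
Product: 14 methyl (1R,2S,5Z,6R)-6-[3-[(tert-butyldimethylsilyl)oxy]propyl]-1,2-dimethyl-5-(1-oxopropan-2-ylidene)-2-[(triethylsilyl)oxy]cyclohexyl oxalate, via allylic hydroperoxide 11 (not isolated), via allylic peracetate 12 (not isolated), via methylene aldehyde 13 (not isolated)
Conditions: O2, tetraphenylporphyrin (1 mol %), white LEDs, Ac2O, pyridine, DMAP (cat.), CH2Cl2, 0 °C; then DBU (0.3 equiv), rt
Reagents that add atoms: dioxygen, O=O
Why: Schenck ene reaction of singlet oxygen at the only alkene puts OOH on the terminal carbon whichever allylic H is taken, acetylation and Kornblum–DeLaMare-type elimination give the aldehyde, and DBU moves the double bond to the ring-exocyclic position through the dienolate; the thermodynamic Z isomer (CHO beside the substituted C6, methyl beside C8H2) is isolated and the E isomer is recycled with DBU, the temporary C7 stereocentre is removed on purpose, and C6 is not epimerised because its H lies in the alkene plane.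

Step 7
Reactants: 14 methyl (1R,2S,5Z,6R)-6-[3-[(tert-butyldimethylsilyl)oxy]propyl]-1,2-dimethyl-5-(1-oxopropan-2-ylidene)-2-[(triethylsilyl)oxy]cyclohexyl oxalate
Product: 15 cesium 2-[[(1R,2S,5Z,6R)-6-[3-[(tert-butyldimethylsilyl)oxy]propyl]-1,2-dimethyl-5-(1-oxopropan-2-ylidene)-2-[(triethylsilyl)oxy]cyclohexyl]oxy]-2-oxoacetate
Conditions: CsOH·H2O (1.0 equiv), THF/H2O, rt, 10 min
Reagents that add atoms: cesium hydroxide, [Cs+].[OH-]
Why: Saponification; hydroxide attacks only the unhindered methyl ester carbonyl of the mixed oxalate and gives the stable cesium half-oxalate.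

Step 8
Reactants: 16 (2E,6E)-farnesol
Product: 17 (2E,6E)-farnesal
Conditions: MnO2, CH2Cl2, rt
Reagents that add atoms: none
Why: Allylic alcohol oxidation with MnO2 gives the enal without touching the other alkenes or the 2E geometry.

Step 9
Reactants: 17 (2E,6E)-farnesal
Product: 18 (3E,7E)-4,8,12-trimethyltrideca-1,3,7,11-tetraene
Conditions: Ph3PCH3Br, KOtBu, THF, 0 °C to rt
Reagents that add atoms: methyltriphenylphosphonium bromide, C[P+](c1ccccc1)(c1ccccc1)c1ccccc1.[Br-]
Why: Wittig methylenation of the conjugated aldehyde gives the terminal diene; no stereocentre is made and the 3E alkene is carried over from farnesal.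

Step 10
Reactants: 15 cesium 2-[[(1R,2S,5Z,6R)-6-[3-[(tert-butyldimethylsilyl)oxy]propyl]-1,2-dimethyl-5-(1-oxopropan-2-ylidene)-2-[(triethylsilyl)oxy]cyclohexyl]oxy]-2-oxoacetate; 18 (3E,7E)-4,8,12-trimethyltrideca-1,3,7,11-tetraene
Product: 19 (2Z)-2-[(2R,3S,4S)-2-[3-[(tert-butyldimethylsilyl)oxy]propyl]-3,4-dimethyl-4-[(triethylsilyl)oxy]-3-[(3E,7E)-4,8,12-trimethyltrideca-3,7,11-trien-1-yl]cyclohexylidene]propanal
Conditions: Ru(bpz)3(PF6)2 (2 mol %), 2,4,6-triisopropylbenzenethiol (5 mol %), H2O (10 equiv), 18 (3 equiv), DME/DMF 3:1, 450 nm LEDs, 30 °C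
Reagents that add atoms: none
Why: Proposed new method: photoredox deoxygenative 1,2-hydroalkylation of a terminal 1,3-diene by a tertiary alkyl oxalate; the excited ruthenium complex oxidises the oxalate carboxylate (about +1.3 V), loss of two CO2 gives the C11 tertiary radical, and this adds to the CH2 terminus of 18 on the face opposite the C6 chain (held axial by A(1,3) strain with the Z-enal) and the C10 OSiEt3 group, which sets C11 with the new chain cis to the C10 methyl; the allyl radical takes H from the hindered arenethiol at its less hindered secondary terminus so the E trisubstituted alkene is kept, the thiyl radical is reduced by the reduced photocatalyst and reprotonated by water, and a photocatalyst of low triplet energy is used so the diene is not sensitised; the closest known reaction type is the redox-neutral photoredox Giese coupling of tertiary alkyl oxalate salts with electron-poor alkenes, here extended to a non-activated diene with thiol hydrogen-atom-transfer termination.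

Step 11
Reactants: 19 (2Z)-2-[(2R,3S,4S)-2-[3-[(tert-butyldimethylsilyl)oxy]propyl]-3,4-dimethyl-4-[(triethylsilyl)oxy]-3-[(3E,7E)-4,8,12-trimethyltrideca-3,7,11-trien-1-yl]cyclohexylidene]propanal
Product: 20 iridal, (2Z)-2-[(2R,3S,4S)-4-hydroxy-2-(3-hydroxypropyl)-3,4-dimethyl-3-[(3E,7E)-4,8,12-trimethyltrideca-3,7,11-trien-1-yl]cyclohexylidene]propanal
Conditions: HF·pyridine, pyridine, THF, 0 °C to rt
Reagents that add atoms: none
Why: Fluoride-mediated desilylation removes the primary tert-butyldimethylsilyl and the tertiary triethylsilyl ether under buffered conditions that leave the enal, the tertiary alcohol and the trisubstituted alkenes alone.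

**Compound list**

1 | (S)-(+)-carvone, (5S)-2-methyl-5-(prop-1-en-2-yl)cyclohex-2-en-1-one | CC1=CC[C@@H](CC1=O)C(C)=C | starting material
2 | (1S,4S,6S)-1-methyl-4-(prop-1-en-2-yl)-7-oxabicyclo[4.1.0]heptan-2-one | O=C1C[C@@H](C(C)=C)C[C@@H]2O[C@]12C | intermediate
3 | (1S,2R,4S)-1-methyl-4-(prop-1-en-2-yl)cyclohexane-1,2-diol (major C2 epimer) | O[C@@H]1C[C@@H](C(C)=C)CC[C@]1(C)O | intermediate
4 | (2S,5S)-2-hydroxy-2-methyl-5-(prop-1-en-2-yl)cyclohexan-1-one | O=C1C[C@@H](C(C)=C)CC[C@]1(C)O | intermediate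
5 | tert-butyl(3-iodopropoxy)dimethylsilane | ICCCO[Si](C)(C)C(C)(C)C | starting material
6 | dilithium enolate alkoxide of 4 (enolate toward C6, alkoxide at C10) | [Li+].[Li+].[O-]C1=C[C@@H](C(C)=C)CC[C@]1(C)[O-] | intermediate
7 | lithium (1S,3R,4S)-3-[3-[(tert-butyldimethylsilyl)oxy]propyl]-1-methyl-2-oxo-4-(prop-1-en-2-yl)cyclohexan-1-olate | [Li+].O=C1[C@H](CCCO[Si](C)(C)C(C)(C)C)[C@@H](C(C)=C)CC[C@]1(C)[O-] | intermediate
8 | (2S,5S,6R)-6-[3-[(tert-butyldimethylsilyl)oxy]propyl]-2-methyl-5-(prop-1-en-2-yl)-2-[(triethylsilyl)oxy]cyclohexan-1-one | O=C1[C@H](CCCO[Si](C)(C)C(C)(C)C)[C@@H](C(C)=C)CC[C@]1(C)O[Si](CC)(CC)CC | intermediate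
9 | lithium (1R,2S,5S,6R)-6-[3-[(tert-butyldimethylsilyl)oxy]propyl]-1,2-dimethyl-5-(prop-1-en-2-yl)-2-[(triethylsilyl)oxy]cyclohexan-1-olate (major C1 epimer) | [Li+].C[C@@]1([O-])[C@H](CCCO[Si](C)(C)C(C)(C)C)[C@@H](C(C)=C)CC[C@]1(C)O[Si](CC)(CC)CC | intermediate
10 | methyl (1R,2S,5S,6R)-6-[3-[(tert-butyldimethylsilyl)oxy]propyl]-1,2-dimethyl-5-(prop-1-en-2-yl)-2-[(triethylsilyl)oxy]cyclohexyl oxalate | C[C@@]1(OC(=O)C(=O)OC)[C@H](CCCO[Si](C)(C)C(C)(C)C)[C@@H](C(C)=C)CC[C@]1(C)O[Si](CC)(CC)CC | intermediate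
11 | methyl (1R,2S,5S,6R)-6-[3-[(tert-butyldimethylsilyl)oxy]propyl]-5-(3-hydroperoxyprop-1-en-2-yl)-1,2-dimethyl-2-[(triethylsilyl)oxy]cyclohexyl oxalate | C[C@@]1(OC(=O)C(=O)OC)[C@H](CCCO[Si](C)(C)C(C)(C)C)[C@@H](C(=C)COO)CC[C@]1(C)O[Si](CC)(CC)CC | intermediate
12 | methyl (1R,2S,5S,6R)-5-[3-(acetylperoxy)prop-1-en-2-yl]-6-[3-[(tert-butyldimethylsilyl)oxy]propyl]-1,2-dimethyl-2-[(triethylsilyl)oxy]cyclohexyl oxalate | C[C@@]1(OC(=O)C(=O)OC)[C@H](CCCO[Si](C)(C)C(C)(C)C)[C@@H](C(=C)COOC(C)=O)CC[C@]1(C)O[Si](CC)(CC)CC | intermediate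
13 | methyl (1R,2S,5S,6R)-6-[3-[(tert-butyldimethylsilyl)oxy]propyl]-1,2-dimethyl-5-(3-oxoprop-1-en-2-yl)-2-[(triethylsilyl)oxy]cyclohexyl oxalate | C[C@@]1(OC(=O)C(=O)OC)[C@H](CCCO[Si](C)(C)C(C)(C)C)[C@@H](C(=C)C=O)CC[C@]1(C)O[Si](CC)(CC)CC | intermediate
14 | methyl (1R,2S,5Z,6R)-6-[3-[(tert-butyldimethylsilyl)oxy]propyl]-1,2-dimethyl-5-(1-oxopropan-2-ylidene)-2-[(triethylsilyl)oxy]cyclohexyl oxalate | C[C@@]1(OC(=O)C(=O)OC)[C@H](CCCO[Si](C)(C)C(C)(C)C)/C(=C(/C)C=O)CC[C@]1(C)O[Si](CC)(CC)CC | intermediate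
15 | cesium 2-[[(1R,2S,5Z,6R)-6-[3-[(tert-butyldimethylsilyl)oxy]propyl]-1,2-dimethyl-5-(1-oxopropan-2-ylidene)-2-[(triethylsilyl)oxy]cyclohexyl]oxy]-2-oxoacetate | [Cs+].C[C@@]1(OC(=O)C([O-])=O)[C@H](CCCO[Si](C)(C)C(C)(C)C)/C(=C(/C)C=O)CC[C@]1(C)O[Si](CC)(CC)CC | intermediate
16 | (2E,6E)-farnesol | CC(C)=CCC/C(C)=C/CC/C(C)=C/CO | starting material
17 | (2E,6E)-farnesal | CC(C)=CCC/C(C)=C/CC/C(C)=C/C=O | intermediate
18 | (3E,7E)-4,8,12-trimethyltrideca-1,3,7,11-tetraene | CC(C)=CCC/C(C)=C/CC/C(C)=C/C=C | intermediate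
19 | (2Z)-2-[(2R,3S,4S)-2-[3-[(tert-butyldimethylsilyl)oxy]propyl]-3,4-dimethyl-4-[(triethylsilyl)oxy]-3-[(3E,7E)-4,8,12-trimethyltrideca-3,7,11-trien-1-yl]cyclohexylidene]propanal | CC(C)=CCC/C(C)=C/CC/C(C)=C/CC[C@@]1(C)[C@H](CCCO[Si](C)(C)C(C)(C)C)/C(=C(/C)C=O)CC[C@]1(C)O[Si](CC)(CC)CC | intermediate
20 | iridal, (2Z)-2-[(2R,3S,4S)-4-hydroxy-2-(3-hydroxypropyl)-3,4-dimethyl-3-[(3E,7E)-4,8,12-trimethyltrideca-3,7,11-trien-1-yl]cyclohexylidene]propanal | CC(C)=CCC/C(C)=C/CC/C(C)=C/CC[C@@]1(C)[C@H](CCCO)/C(=C(/C)C=O)CC[C@]1(C)O | target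

**Step count and risks**

Total steps: 11. Longest linear sequence: 9 (Steps 1–7, 10, 11).

The three steps most likely to fail:

Step 10 (the proposed new reaction). The risks are:
- reduction of the C11 radical by the thiol before it meets the diene;
- hydrogen transfer to the tertiary terminus of the allyl radical, giving the regioisomeric alkene;
- thiyl-mediated E/Z erosion in the chain;
- incomplete facial control at C11.

The fallback uses known chemistry, sets out from 15 and comes back at 19. Cesium oxalate 15 is coupled with methyl acrylate under the established conditions for tertiary oxalate salts (Ir[dF(CF3)ppy]2(dtbbpy)PF6, H2O, DME/DMF, blue LEDs, 60 °C) to give the propanoate ester F6. LiOH in THF/H2O gives the propanoic acid F7, and N-hydroxyphthalimide with N,N'-diisopropylcarbodiimide gives the redox-active ester F8. In parallel, geranylacetone is converted with LiN(iPr)2, ClP(O)(OEt)2 and again LiN(iPr)2 through the enol phosphate F9 into the terminal enyne F10, and carboalumination and iodination (Me3Al, Cp2ZrCl2; I2) give the E-alkenyl iodide F11. Nickel-electrocatalytic decarboxylative alkenylation of F8 with F11 (NiCl2·6H2O, 2,2'-bipyridine, AgNO3, magnesium anode, carbon cathode, DMF) forms the C13–C14 bond with retention of the alkene geometry and gives 19.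

Step 6. The isopropenyl group is a slow singlet-oxygen acceptor, and the isomerisation may give an unfavourable Z/E ratio. The fallback sets out from 10 and comes back at 13. Ene chlorination of 10 (Ca(OCl)2, solid CO2, CH2Cl2/H2O, 0 °C) gives the allylic chloride F5. Oxidation with N-methylmorpholine N-oxide, NaHCO3 and catalytic NaI in MeCN gives the methylene aldehyde 13, which is taken on to 14 with DBU as in Step 6.

Step 4. The one-flask dianion alkylation and silylation may suffer from slow C-alkylation or incomplete O-silylation. The fallback sets out from 1 and comes back at 8. The cross-conjugated lithium enolate of 1 (LiN(iPr)2, THF, DMPU) is alkylated with 5 to give the trans-alkylated carvone F1. H2O2/NaOH gives the epoxy ketone F2, LiAlH4 gives the diol F3, and Dess–Martin periodinane gives the hydroxy ketone F4. Et3SiOTf and 2,6-lutidine then give 8.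

**Further compounds**

F1 | step 4 | (5S,6R)-6-[3-[(tert-butyldimethylsilyl)oxy]propyl]-2-methyl-5-(prop-1-en-2-yl)cyclohex-2-en-1-one | O=C1[C@H](CCCO[Si](C)(C)C(C)(C)C)[C@@H](C(C)=C)CC=C1C
F2 | step 4 | (1S,3R,4S,6S)-3-[3-[(tert-butyldimethylsilyl)oxy]propyl]-1-methyl-4-(prop-1-en-2-yl)-7-oxabicyclo[4.1.0]heptan-2-one | O=C1[C@H](CCCO[Si](C)(C)C(C)(C)C)[C@@H](C(C)=C)C[C@@H]2O[C@]12C
F3 | step 4 | (1S,2R,3R,4S)-3-[3-[(tert-butyldimethylsilyl)oxy]propyl]-1-methyl-4-(prop-1-en-2-yl)cyclohexane-1,2-diol | O[C@@H]1[C@H](CCCO[Si](C)(C)C(C)(C)C)[C@@H](C(C)=C)CC[C@]1(C)O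
F4 | step 4 | (2S,5S,6R)-6-[3-[(tert-butyldimethylsilyl)oxy]propyl]-2-hydroxy-2-methyl-5-(prop-1-en-2-yl)cyclohexan-1-one | O=C1[C@H](CCCO[Si](C)(C)C(C)(C)C)[C@@H](C(C)=C)CC[C@]1(C)O
F5 | step 6 | methyl (1R,2S,5S,6R)-6-[3-[(tert-butyldimethylsilyl)oxy]propyl]-5-(3-chloroprop-1-en-2-yl)-1,2-dimethyl-2-[(triethylsilyl)oxy]cyclohexyl oxalate | C[C@@]1(OC(=O)C(=O)OC)[C@H](CCCO[Si](C)(C)C(C)(C)C)[C@@H](C(=C)CCl)CC[C@]1(C)O[Si](CC)(CC)CC
F6 | step 10 | methyl 3-[(1S,2S,5Z,6R)-6-[3-[(tert-butyldimethylsilyl)oxy]propyl]-1,2-dimethyl-5-(1-oxopropan-2-ylidene)-2-[(triethylsilyl)oxy]cyclohexyl]propanoate | COC(=O)CC[C@@]1(C)[C@H](CCCO[Si](C)(C)C(C)(C)C)/C(=C(/C)C=O)CC[C@]1(C)O[Si](CC)(CC)CC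
F7 | step 10 | 3-[(1S,2S,5Z,6R)-6-[3-[(tert-butyldimethylsilyl)oxy]propyl]-1,2-dimethyl-5-(1-oxopropan-2-ylidene)-2-[(triethylsilyl)oxy]cyclohexyl]propanoic acid | OC(=O)CC[C@@]1(C)[C@H](CCCO[Si](C)(C)C(C)(C)C)/C(=C(/C)C=O)CC[C@]1(C)O[Si](CC)(CC)CC
F8 | step 10 | 1,3-dioxoisoindolin-2-yl 3-[(1S,2S,5Z,6R)-6-[3-[(tert-butyldimethylsilyl)oxy]propyl]-1,2-dimethyl-5-(1-oxopropan-2-ylidene)-2-[(triethylsilyl)oxy]cyclohexyl]propanoate | O=C(CC[C@@]1(C)[C@H](CCCO[Si](C)(C)C(C)(C)C)/C(=C(/C)C=O)CC[C@]1(C)O[Si](CC)(CC)CC)ON2C(=O)c3ccccc3C2=O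
F9 | step 10 | diethyl (5E)-6,10-dimethylundeca-1,5,9-trien-2-yl phosphate | C=C(CC/C=C(\C)CCC=C(C)C)OP(=O)(OCC)OCC
F10 | step 10 | (5E)-6,10-dimethylundeca-5,9-dien-1-yne | C#CCC/C=C(\C)CCC=C(C)C
F11 | step 10 | (1E,5E)-1-iodo-2,6,10-trimethylundeca-1,5,9-triene | I/C=C(\C)CC/C=C(\C)CCC=C(C)C
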